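**Strategy.** The 2,2-dimethyl-2H-pyran ring is disconnected at C4–C4a and O1–C2, which leads back to a phenol and 3-methylbut-2-enal. The key step exploits that C4a (C3' of the aryl ring) sits between the oxygen-bearing carbons C8a and C5 and is the only free position ortho to the phenol oxygen: boron-templated ortho-aldol, ortho-quinone methide formation and oxa-6π electrocyclisation build the pyran in one operation. Its precursor is 2-ethynyl-5-(triisopropylsilyloxy)phenol; the ethynyl group later supplies C2 and C3 of the benzofuran through Sonogashira coupling and 5-endo-dig cyclisation with 4-iodo-6-prenylresorcinol, so that only one silyl group has to be removed at the end.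

Key step: step 7

Remark: the target has no stereocentre and no stereogenic double bond, so no stereocontrol is needed. 4,6-Dibromoresorcinol, 2,4-dihydroxybenzaldehyde, prenyl bromide and 3-methylbut-2-enal are taken as commercial.

**Route**

Step 1
Reactants: 1 4,6-dibromobenzene-1,3-diol
Product: 2 1,5-dibromo-2,4-bis(methoxymethoxy)benzene
Conditions: NaH (2.4 equiv), DMF, 0 °C; MOMCl (2.4 equiv), 0 °C → rt
Reagents that add atoms: chloromethyl methyl ether (MOMCl), COCCl
Why: Williamson-type O-alkylation of both phenoxides; the MOM ethers should survive organolithium chemistry and stabilise an ortho-lithio species by chelation.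

Step 2
Reactants: 2 1,5-dibromo-2,4-bis(methoxymethoxy)benzene; 3 1-bromo-3-methylbut-2-ene (prenyl bromide)
Product: 5 1-bromo-2,4-bis(methoxymethoxy)-5-(3-methylbut-2-en-1-yl)benzene, via aryllithium 4 (not isolated)
Conditions: n-BuLi (1.0 equiv), THF, −78 °C; CuBr·SMe2 (10 mol%), 3 (1.3 equiv), −78 → 0 °C
Reagents that add atoms: none
Why: Mono bromine–lithium exchange (a second exchange on the electron-rich aryllithium is slow) followed by copper-catalysed allylic substitution at the unhindered primary carbon of prenyl bromide (SN2) should give the linear prenyl arene.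

Step 3
Reactants: 5 1-bromo-2,4-bis(methoxymethoxy)-5-(3-methylbut-2-en-1-yl)benzene
Product: 7 1-iodo-2,4-bis(methoxymethoxy)-5-(3-methylbut-2-en-1-yl)benzene, via aryllithium 6 (not isolated)
Conditions: n-BuLi (1.1 equiv), THF, −78 °C; I2 (1.2 equiv), THF, −78 °C; aq. Na2S2O3
Reagents that add atoms: iodine, II
Why: Bromine–lithium exchange and iodinolysis of the aryllithium; at −78 °C iodine should be consumed by the carbanion before it can touch the prenyl alkene, and the iodide allows a mild Sonogashira coupling later.

Step 4
Reactants: 7 1-iodo-2,4-bis(methoxymethoxy)-5-(3-methylbut-2-en-1-yl)benzene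
Product: 8 4-iodo-6-(3-methylbut-2-en-1-yl)benzene-1,3-diol
Conditions: HCl (1.25 M in MeOH), rt → 40 °C
Reagents that add atoms: none
Why: Acid-catalysed acetal exchange removes both MOM groups; dilute acid at modest temperature should leave the prenyl double bond and the aryl iodide intact.

Step 5
Reactants: 9 2,4-dihydroxybenzaldehyde
Product: 10 2-hydroxy-4-[(triisopropylsilyl)oxy]benzaldehyde
Conditions: TIPSCl (1.05 equiv), imidazole (2.2 equiv), DMF, 0 °C → rt
Reagents that add atoms: chlorotriisopropylsilane (TIPSCl), CC(C)[Si](Cl)(C(C)C)C(C)C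
Why: Selective O-silylation of the more acidic, unhindered 4-OH; the 2-OH is held in a hydrogen bond to the formyl group and should stay free.

Step 6
Reactants: 10 2-hydroxy-4-[(triisopropylsilyl)oxy]benzaldehyde
Product: 11 2-ethynyl-5-[(triisopropylsilyl)oxy]phenol
Conditions: dimethyl (1-diazo-2-oxopropyl)phosphonate (1.5 equiv), K2CO3 (3 equiv), MeOH, 0 °C → rt
Reagents that add atoms: dimethyl (1-diazo-2-oxopropyl)phosphonate (Bestmann–Ohira reagent), COP(=O)(OC)C(=[N+]=[N-])C(C)=O
Why: Seyferth–Gilbert homologation in its Bestmann–Ohira form converts the aldehyde into the terminal alkyne; the hindered TIPS ether should resist methanolysis (the 2-phenoxide disfavours loss of a second phenoxide), and without a metal the ortho-ethynylphenol should not cyclise.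

Step 7
Reactants: 11 2-ethynyl-5-[(triisopropylsilyl)oxy]phenol; 12 3-methylbut-2-enal
Product: 15 8-ethynyl-2,2-dimethyl-5-[(triisopropylsilyl)oxy]-2H-chromene, via benzodioxaborin 13 (not isolated), via ortho-quinone methide 14 (not isolated)
Conditions: PhB(OH)2 (1.1 equiv), EtCO2H (0.3 equiv), toluene, reflux, Dean–Stark
Reagents that add atoms: none
Why: Phenol 11 and phenylboronic acid should form an aryl boronate that binds the aldehyde of 12 and delivers it to the ortho carbon through a six-membered chelate (ortho-aldol, C4–C4a bond) to give benzodioxaborin 13, which at reflux releases the boron unit to give ortho-quinone methide 14, and 14 then closes to the pyran (O1–C2 bond). The closest known reaction type is the phenylboronic acid-mediated condensation of phenols with α,β-unsaturated aldehydes to 2H-chromenes, a formal [3+3] annulation. The single ring is closed by a thermal disrotatory oxa-6π electrocyclisation of the (Z)-dienone 14, after the carbon–carbon bond was made intermolecularly; no stereocentre arises because C2 carries two methyl groups. The step needs ortho regioselectivity and a single oxygen able to close the ring: the boron tether reaches only an ortho carbon, the other ortho position carries the ethynyl group, and the second oxygen is blocked as the TIPS ether, so only the carbon between the two oxygens can react and only O1 can close. The terminal alkyne and the silyl ether should be inert to these weakly acidic, metal-free conditions.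

Step 8
Reactants: 8 4-iodo-6-(3-methylbut-2-en-1-yl)benzene-1,3-diol; 15 8-ethynyl-2,2-dimethyl-5-[(triisopropylsilyl)oxy]-2H-chromene
Product: 17 2-{2,2-dimethyl-5-[(triisopropylsilyl)oxy]-2H-chromen-8-yl}-5-(3-methylbut-2-en-1-yl)-1-benzofuran-6-ol, via diarylalkyne 16 (not isolated)
Conditions: Pd(PPh3)2Cl2 (5 mol%), CuI (10 mol%), Et3N, degassed DMF, rt then 70 °C, Ar
Reagents that add atoms: none
Why: Sonogashira coupling followed by metal-promoted 5-endo-dig hydroalkoxylation by the hydroxyl ortho to the alkyne (heteroannulation); the hydroxyl next to the prenyl group cannot reach the alkyne and the chromene oxygen is an ether, so a single benzofuran should form.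

Step 9
Reactants: 17 2-{2,2-dimethyl-5-[(triisopropylsilyl)oxy]-2H-chromen-8-yl}-5-(3-methylbut-2-en-1-yl)-1-benzofuran-6-ol
Product: 18 kanzonol V
Conditions: TBAF (1.2 equiv), AcOH (1.2 equiv), THF, 0 °C → rt
Reagents that add atoms: none
Why: Fluoride-induced cleavage of the aryl silyl ether; the buffered, non-acidic conditions should spare the chromene double bond and the ortho-prenylphenol.

**Compound list**

1 | 4,6-dibromobenzene-1,3-diol | Oc1cc(O)c(Br)cc1Br | starting material
2 | 1,5-dibromo-2,4-bis(methoxymethoxy)benzene | COCOc1cc(OCOC)c(Br)cc1Br | intermediate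
3 | 1-bromo-3-methylbut-2-ene (prenyl bromide) | CC(C)=CCBr | starting material
4 | [5-bromo-2,4-bis(methoxymethoxy)phenyl]lithium | [Li]c1cc(Br)c(OCOC)cc1OCOC | intermediate
5 | 1-bromo-2,4-bis(methoxymethoxy)-5-(3-methylbut-2-en-1-yl)benzene | COCOc1cc(OCOC)c(CC=C(C)C)cc1Br | intermediate
6 | [2,4-bis(methoxymethoxy)-5-(3-methylbut-2-en-1-yl)phenyl]lithium | [Li]c1cc(CC=C(C)C)c(OCOC)cc1OCOC | intermediate
7 | 1-iodo-2,4-bis(methoxymethoxy)-5-(3-methylbut-2-en-1-yl)benzene | COCOc1cc(OCOC)c(CC=C(C)C)cc1I | intermediate
8 | 4-iodo-6-(3-methylbut-2-en-1-yl)benzene-1,3-diol | CC(C)=CCc1cc(I)c(O)cc1O | intermediate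
9 | 2,4-dihydroxybenzaldehyde | O=Cc1ccc(O)cc1O | starting material
10 | 2-hydroxy-4-[(triisopropylsilyl)oxy]benzaldehyde | CC(C)[Si](Oc1ccc(C=O)c(O)c1)(C(C)C)C(C)C | intermediate
11 | 2-ethynyl-5-[(triisopropylsilyl)oxy]phenol | C#Cc1ccc(O[Si](C(C)C)(C(C)C)C(C)C)cc1O | intermediate
12 | 3-methylbut-2-enal | CC(C)=CC=O | starting material
13 | 8-ethynyl-4-(2-methylprop-1-en-1-yl)-2-phenyl-5-[(triisopropylsilyl)oxy]-4H-1,3,2-benzodioxaborinine (racemic at C4) | CC(C)=CC1OB(c2ccccc2)Oc2c(C#C)ccc(O[Si](C(C)C)(C(C)C)C(C)C)c21 | intermediate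
14 | (6Z)-2-ethynyl-6-(3-methylbut-2-en-1-ylidene)-5-[(triisopropylsilyl)oxy]cyclohexa-2,4-dien-1-one | CC(C)=C/C=C1\C(=O)C(C#C)=CC=C1O[Si](C(C)C)(C(C)C)C(C)C | intermediate
15 | 8-ethynyl-2,2-dimethyl-5-[(triisopropylsilyl)oxy]-2H-chromene | CC1(C)C=Cc2c(O[Si](C(C)C)(C(C)C)C(C)C)ccc(C#C)c2O1 | intermediate
16 | 4-({2,2-dimethyl-5-[(triisopropylsilyl)oxy]-2H-chromen-8-yl}ethynyl)-6-(3-methylbut-2-en-1-yl)benzene-1,3-diol | CC(C)=CCc1cc(C#Cc2ccc(O[Si](C(C)C)(C(C)C)C(C)C)c3c2OC(C)(C)C=C3)c(O)cc1O | intermediate
17 | 2-{2,2-dimethyl-5-[(triisopropylsilyl)oxy]-2H-chromen-8-yl}-5-(3-methylbut-2-en-1-yl)-1-benzofuran-6-ol | CC(C)=CCc1cc2cc(-c3ccc(O[Si](C(C)C)(C(C)C)C(C)C)c4c3OC(C)(C)C=C4)oc2cc1O | intermediate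
18 | kanzonol V, 2-(5-hydroxy-2,2-dimethyl-2H-chromen-8-yl)-5-(3-methylbut-2-en-1-yl)-1-benzofuran-6-ol | CC(C)=CCc1cc2cc(-c3ccc(O)c4c3OC(C)(C)C=C4)oc2cc1O | target

**Step count and risks**

Total step count: 9. Longest linear sequence: 6 (steps 1, 2, 3, 4, 8, 9).

Steps most likely to fail:

1. Step 7. The ortho-aldol at the carbon flanked by the hydroxyl and the bulky silyloxy group may be slow, which would leave time for the ethynylphenol to oligomerise or to cyclise onto its own alkyne. The fallback sets out from 11 and comes back to the route at 15. O-Alkylation of 11 with 3-chloro-3-methylbut-1-yne (K2CO3, KI, acetone, reflux) should give the aryl 1,1-dimethylpropargyl ether 1-ethynyl-2-[(2-methylbut-3-yn-2-yl)oxy]-4-[(triisopropylsilyl)oxy]benzene F1. Heating it in xylene at 140 °C should bring about aromatic propargyl Claisen rearrangement to the free ortho carbon, 1,5-hydrogen shift and oxa-6π electrocyclisation to give 15. In this variant the two ring bonds are made in separate operations.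

2. Step 6. Methanolysis of the aryl silyl ether and incomplete homologation of the aldehyde, which is deactivated as its phenoxide, may erode the yield. The fallback sets out from 10 and comes back at 11 by a Corey–Fuchs sequence that avoids methoxide. Dibromo-olefination of 10 (CBr4, PPh3, CH2Cl2, 0 °C) should give 2-(2,2-dibromoethenyl)-5-[(triisopropylsilyl)oxy]phenol F2. Treatment with n-BuLi (3.2 equiv, THF, −78 °C, then aq. NH4Cl) should give 11 by bromine–lithium exchange and Fritsch–Buttenberg–Wiechell rearrangement.

3. Step 2. The aryl metal may attack the tertiary end of the allyl system (SN2′), or halogen–metal scrambling with prenyl bromide may lead to reduced arene and homo-coupling. The fallback sets out from 2 and comes back at 5. Aryllithium 4, generated as in step 2, is quenched with iodine to give 1-bromo-5-iodo-2,4-bis(methoxymethoxy)benzene F3. A chemoselective Suzuki–Miyaura coupling at the carbon–iodine bond with prenylboronic acid pinacol ester (Pd(dppf)Cl2, K3PO4, THF/H2O, 60 °C) should then give 5.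

**Further compounds**

F1 | step 7 | 1-ethynyl-2-[(2-methylbut-3-yn-2-yl)oxy]-4-[(triisopropylsilyl)oxy]benzene | C#Cc1ccc(O[Si](C(C)C)(C(C)C)C(C)C)cc1OC(C)(C)C#C
F2 | step 6 | 2-(2,2-dibromoethenyl)-5-[(triisopropylsilyl)oxy]phenol | BrC(Br)=Cc1ccc(O[Si](C(C)C)(C(C)C)C(C)C)cc1O
F3 | step 2 | 1-bromo-5-iodo-2,4-bis(methoxymethoxy)benzene | COCOc1cc(OCOC)c(I)cc1Br
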